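Start from Sunday's run, which is the very flask asked about, followed as far as 8.00 min.

all flasks: starting material 0.061 M; reagent 0.0732 M; third substrate 0.0122 M
- Sunday's: second substrate 0.061 M; the very flask that is asked about, followed so far
- flask: second substrate 0.0610 M; time 40 min

- Sunday's (time / min: target / %, side product / %, starting material / %): 0.667: 1, 0, 99; 1.00: 3, 1, 98; 2.00: 5, 6, 88; 3.00: 5, 6, 87; 5.00: 12, 18, 81; 8.00: 8, 25, 68

(standard deviation of a reading: 1.5 percentage points)

- where most of what was charged as starting material, at 40 min is found (target / starting material / side product)
- the largest share itself, whichever of these holds it, in percent of the starting material charged

- in percentages every species weighs as the starting material in it: one side product counts as two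

Read the target column first: from 2.00 min on it wanders between 5% and 12%, while the side product climbs to 25%. So suppose that a molecule of starting material has two forks: it meets reagent and becomes target, or it meets target and becomes side product. A flat target column then means that both forks are taken equally often. On that supposition each reagent spent removes two starting material, and c(target) over c(reagent) stands still.

Reagent is not read, so reckon it. As a rough balance, suppose the third substrate takes reagent equal to its whole charge, the second substrate takes none, and the lost starting material takes reagent equal to half its own amount. This leaves c(reagent) = 0.0512 M at 8.00 min. Now read the last target row, which carries a scatter of 1.5 percentage points: c(target) over c(reagent) comes to 0.0952. Call this the hold-up ratio, a selectivity factor read from concentrations.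

Next read the starting-material column. Taking the loss as first order in both partners, c(starting material) over c(reagent) falls exponentially from 1.00. The last row reads it as 0.810 at 8.00 min, so at 40 min I expect 0.348. My own reckoning then gives c(starting material) = 0.0128 M and c(reagent) = 0.0369 M. That means 21.0% starting material, 5.76% target and 73.2% side product.

The forecast names side product at 67%, with a range of 52% to 78%, holding that “nearly everything consumed ends up as side product”. Its share is lower than mine.

The flask gives side product at 76.1%.

    starting material + reagent → target (k = 0.521 L mol⁻¹ min⁻¹)
    second substrate + reagent → second product (k = 0.0198 L mol⁻¹ min⁻¹)
    third substrate + reagent → third product (k = 5.69 L mol⁻¹ min⁻¹)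
    second substrate ⇌ dormant form (K = 2.10, k = 0.0357 min⁻¹)
    third substrate → decomposition product (k = 9.09 × 10⁻⁶ min⁻¹)
    starting material + target → side product (k = 5.03 L mol⁻¹ min⁻¹)

Carry the hold-up ratio over. In this flask at 40.0 min, reagent stands at 44.7% of its charge, so 0.0952 gives 5.11% target, and the flask holds 6.22%. Now take the neighbour flask charged with 0.018 M of reagent and read at 40.0 min. Its reagent stands at 10.1% of that charge, so the same ratio gives 0.284% target, and that flask holds 0.379%. Its starting material stands at 77.9%, and its side product at 21.7%.

The numbers in the tables stem from a simulated flask with made-up constants.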